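**Retrosynthetic overview** (labdane numbering)
1. Last operation: C11–C12 and C8–C9 are cut together. The target falls back to a monocyclic ring-A aldehyde, 4-[(1S,2S)-2-ethenyl-6,6-bis(hydroxymethyl)-2-methylcyclohexyl]butanal, and racemic 4-acetoxy-3-methylideneoxolan-2-one.
2. Enabling feature: the C17 formyl group sits on C8 of ring B, next to C9, which carries C11. An enamine-derived electrophilic C8 radical can add across a C9=C11 vinyl group on quaternary C10 and pass the spin to C11. C12 is the β-carbon of the C16 lactone carbonyl and C14 can carry a leaving group, so C11 is captured at C12 and loss of acetate forms C13=C14. Both new centres are equatorial on the trans-decalin, and C8 is epimerisable.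
3. Ring-A aldehyde: from diethyl 4-oxocyclohexane-1,1-dicarboxylate via the 2-methyl enone. The steps are Cu-catalysed asymmetric conjugate addition (C5–C6) with anti aldol trapping by formaldehyde (C10–C9), C1 deoxygenation, malonate reduction (C18/C19 diol) and methylenation of the C9 aldehyde.
4. Lactone partner: Morita–Baylis–Hillman adduct, lactonisation, acetylation.
5. Ring order: ring A is bought, the lactone ring closes in step 2, and ring B closes last, in step 13.

Key step: step 13

Assumption: the lactone partner is used as the racemate because its only stereocentre (C14) is destroyed in the key step. Locants C1–C20 in the text follow labdane numbering.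

Step 1
Reactants: 1 methyl acrylate; 2 (tert-butyldimethylsilyloxy)acetaldehyde
Product: 3 methyl 2-[2-(tert-butyldimethylsilyloxy)-1-hydroxyethyl]prop-2-enoate (racemic)
Conditions: DABCO (0.5 equiv), 1,4-dioxane–H2O, rt
Reagents that add atoms: none
Why: Morita–Baylis–Hillman reaction of an acrylate with a reactive α-oxy aldehyde; the carbinol centre is formed racemic on purpose because it is erased in step 13.

Step 2
Reactants: 3 methyl 2-[2-(tert-butyldimethylsilyloxy)-1-hydroxyethyl]prop-2-enoate
Product: 5 4-hydroxy-3-methylideneoxolan-2-one (racemic), via diol ester 4 (not isolated)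
Conditions: 1 M aq. HCl, THF, rt
Reagents that add atoms: none
Why: acid desilylation frees the primary alcohol, which should lactonise onto the methyl ester (acid-catalysed transesterification to the five-membered ring).

Step 3
Reactants: 5 4-hydroxy-3-methylideneoxolan-2-one
Product: 6 4-acetoxy-3-methylideneoxolan-2-one (racemic)
Conditions: Ac2O (1.2 equiv), Sc(OTf)3 (1 mol %), MeCN, 0 °C
Reagents that add atoms: acetic anhydride, CC(=O)OC(C)=O
Why: Lewis-acid-catalysed O-acetylation avoids nucleophilic amines, which could transpose the allylic acetate by SN2′ attack.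

Step 4
Reactants: 7 diethyl 4-oxocyclohexane-1,1-dicarboxylate
Product: 9 diethyl 3-methyl-4-oxocyclohexane-1,1-dicarboxylate (racemic), via lithium enolate 8 (not isolated)
Conditions: LDA (1.05 equiv), THF, −78 °C; MeI, −78 to 0 °C
Reagents that add atoms: iodomethane, CI
Why: kinetic enolate alkylation of a symmetric ketone whose two α-positions are equivalent and whose malonate carbon cannot enolise; the new centre is flattened in step 5.

Step 5
Reactants: 9 diethyl 3-methyl-4-oxocyclohexane-1,1-dicarboxylate
Product: 11 diethyl 3-methyl-4-oxocyclohex-2-ene-1,1-dicarboxylate, via chloro ketone 10 (not isolated)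
Conditions: SO2Cl2 (1.05 equiv), CH2Cl2, 0 °C to rt; solvent change; LiCl (0.3 equiv), DMF, 100 °C
Reagents that add atoms: none
Why: α-chlorination through the more substituted enol followed by dehydrochlorination is the classical 2-methylcyclohexanone to 2-methylcyclohexenone sequence, run well below Krapcho dealkoxycarbonylation temperatures.

Step 6
Reactants: 11 diethyl 3-methyl-4-oxocyclohex-2-ene-1,1-dicarboxylate; 12 2-(3-chloropropyl)-1,3-dioxolane
Product: 15 diethyl (2S,3R)-2-[3-(1,3-dioxolan-2-yl)propyl]-3-(hydroxymethyl)-3-methyl-4-oxocyclohexane-1,1-dicarboxylate, via Grignard reagent 13 (not isolated), via magnesium enolate 14 (not isolated)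
Conditions: 12, Mg, THF, 40 °C; Cu(OTf)2 (5 mol %), chiral hydroxyalkyl-imidazolinium salt (NHC precursor, 7 mol %, the enantiomer that gives 2S), 11, Et2O–THF, −30 °C; monomeric CH2O in THF, −78 to −30 °C; aq. NH4Cl
Reagents that add atoms: formaldehyde, C=O
Why: Cu/NHC-catalysed asymmetric conjugate addition of a Grignard reagent to a 2-methylcyclohexenone with trapping of the regiodefined magnesium enolate (tandem conjugate addition–aldol); the ligand sets C5, and formaldehyde enters C10 anti to the new pseudo-axial side chain, so C9 ends trans and the methyl group cis to that chain.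

Step 7
Reactants: 15 diethyl (2S,3R)-2-[3-(1,3-dioxolan-2-yl)propyl]-3-(hydroxymethyl)-3-methyl-4-oxocyclohexane-1,1-dicarboxylate
Product: 17 diethyl (2S,3R)-2-[3-(1,3-dioxolan-2-yl)propyl]-3-(hydroxymethyl)-3-methylcyclohexane-1,1-dicarboxylate, via tosylhydrazone 16 (not isolated)
Conditions: TsNHNH2, EtOH, 70 °C; evaporate; catecholborane (3 equiv), CHCl3, 0 °C; NaOAc·3H2O, reflux
Reagents that add atoms: none
Why: tosylhydrazone reduction (Caglioti type, catecholborane variant) removes the C1 carbonyl while esters, acetal and both non-epimerisable stereocentres stay untouched.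

Step 8
Reactants: 17 diethyl (2S,3R)-2-[3-(1,3-dioxolan-2-yl)propyl]-3-(hydroxymethyl)-3-methylcyclohexane-1,1-dicarboxylate
Product: 18 [(2S,3R)-2-[3-(1,3-dioxolan-2-yl)propyl]-3-methylcyclohexane-1,1,3-triyl]trimethanol
Conditions: LiAlH4, THF, 0 °C to rt
Reagents that add atoms: none
Why: hydride reduction of the gem-diester gives the C18/C19 diol; C4 carries two equal groups and is no stereocentre, and the acetal is inert.

Step 9
Reactants: 18 [(2S,3R)-2-[3-(1,3-dioxolan-2-yl)propyl]-3-methylcyclohexane-1,1,3-triyl]trimethanol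
Product: 19 {(7S,8R)-7-[3-(1,3-dioxolan-2-yl)propyl]-3,3,8-trimethyl-2,4-dioxaspiro[5.5]undecan-8-yl}methanol
Conditions: 2,2-dimethoxypropane, PPTS (cat.), CH2Cl2, rt
Reagents that add atoms: 2,2-dimethoxypropane, COC(C)(C)OC
Why: thermodynamic acetalisation picks the 1,3-diol on C4 (six-membered 1,3-dioxane) and leaves the C9 carbinol free, since any ring through C9–OH would be eight-membered.

Step 10
Reactants: 19 {(7S,8R)-7-[3-(1,3-dioxolan-2-yl)propyl]-3,3,8-trimethyl-2,4-dioxaspiro[5.5]undecan-8-yl}methanol
Product: 20 (7R,8R)-7-[3-(1,3-dioxolan-2-yl)propyl]-3,3,8-trimethyl-2,4-dioxaspiro[5.5]undecane-8-carbaldehyde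
Conditions: TPAP (5 mol %), NMO, 4 Å MS, CH2Cl2, rt
Reagents that add atoms: none
Why: Ley–Griffith oxidation is neutral, so both acetals survive, and the aldehyde formed is non-enolisable (the descriptor at C7 changes only through CIP priorities).

Step 11
Reactants: 20 (7R,8R)-7-[3-(1,3-dioxolan-2-yl)propyl]-3,3,8-trimethyl-2,4-dioxaspiro[5.5]undecane-8-carbaldehyde
Product: 21 (7S,8S)-7-[3-(1,3-dioxolan-2-yl)propyl]-8-ethenyl-3,3,8-trimethyl-2,4-dioxaspiro[5.5]undecane
Conditions: Ph3PCH3Br, KOtBu, THF, 0 to 40 °C
Reagents that add atoms: methyltriphenylphosphonium bromide, C[P+](c1ccccc1)(c1ccccc1)c1ccccc1.[Br-]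
Why: Wittig methylenation of a hindered, non-enolisable aldehyde installs C11 and gives the C9=C11 vinyl group on quaternary C10.

Step 12
Reactants: 21 (7S,8S)-7-[3-(1,3-dioxolan-2-yl)propyl]-8-ethenyl-3,3,8-trimethyl-2,4-dioxaspiro[5.5]undecane
Product: 22 4-[(1S,2S)-2-ethenyl-6,6-bis(hydroxymethyl)-2-methylcyclohexyl]butanal
Conditions: 1 M aq. HCl–THF, rt
Reagents that add atoms: water, O
Why: aqueous acid hydrolysis should open the dioxolane and the acetonide in one operation, while the isolated vinyl group and both stereocentres are inert.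

Step 13
Reactants: 22 4-[(1S,2S)-2-ethenyl-6,6-bis(hydroxymethyl)-2-methylcyclohexyl]butanal; 6 4-acetoxy-3-methylideneoxolan-2-one
Product: 25 (1R,2S,4aS,8aS)-5,5-bis(hydroxymethyl)-8a-methyl-1-[2-(2-oxo-2,5-dihydrofuran-3-yl)ethyl]decahydronaphthalene-2-carbaldehyde, via enamine 23 (not isolated), via C11 radical iminium 24 (not isolated)
Conditions: [Ir(dF(CF3)ppy)2(dtbbpy)]PF6 (1 mol %), rac-5-benzyl-2,2,3-trimethylimidazolidin-4-one·TFA (20 mol %), 6 (3 equiv), 2,6-lutidine (1.5 equiv), degassed DME (0.05 M), blue LEDs (450 nm), rt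
Reagents that add atoms: none
Why: Proposed new method: the C17 aldehyde condenses with the imidazolidinone to enamine 23, which excited Ir(III) oxidises to an electrophilic enaminyl radical cation centred on C8; this radical is polarity-mismatched with electron-poor 6 but adds to the unactivated vinyl group at C9, the spin moves to C11 as the nucleophilic primary radical 24 that is matched to the exocyclic C12 methylene of 6 (C11–C12 bond), and Ir(II) reduces the resulting C13 α-lactonyl radical to an enolate that expels the C14 acetate (E1cB), which forms the C13=C14 butenolide and closes a redox-neutral cycle before the iminium is hydrolysed. The closest known reaction types are the photoredox/enamine α-alkylation of aldehydes with tethered simple olefins, which is ended by thiol hydrogen transfer, and the radical addition–elimination allylation with Morita–Baylis–Hillman acetates or allyl sulfones; new is only that the second replaces the hydrogen transfer of the first. Ring B closes 6-exo-trig through a chair-like transition state whose tether ends (C6 on C5, C9 on C10) are locked trans-diequatorial on ring A, so that only the trans-decalin can form. C9 is set by the vinyl rotamer that keeps C11 pseudo-equatorial (anti to C5), because the pseudo-axial rotamer pushes C11 against the axial hydrogens on C5 and C7; C8 is set by the pseudo-equatorial iminium substituent and, being α to the iminium/aldehyde, any axial epimer should drain through the enamine to the all-equatorial thermodynamic aldehyde. The step needs chemoselectivity among the radicals and 6-exo over 7-endo closure: the first is secured by the alternation electrophilic C8 radical, neutral alkene, nucleophilic C11 radical, electron-poor alkene, the second by quaternary C10 next to the alkene (gem-dialkyl acceleration of exo closure) and by the short ring-anchored tether. The free C18/C19 hydroxyl groups are spectators for the enamine, radical and electron-transfer events, and the racemic C14 centre of 6 is erased, so one isomer of 25 should result.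

**Compound list**
1 | methyl acrylate | C=CC(=O)OC | starting material
2 | (tert-butyldimethylsilyloxy)acetaldehyde | CC(C)(C)[Si](C)(C)OCC=O | starting material
3 | methyl 2-[2-(tert-butyldimethylsilyloxy)-1-hydroxyethyl]prop-2-enoate (racemic) | C=C(C(=O)OC)C(O)CO[Si](C)(C)C(C)(C)C | intermediate
4 | methyl 2-(1,2-dihydroxyethyl)prop-2-enoate (racemic, not isolated) | C=C(C(=O)OC)C(O)CO | intermediate
5 | 4-hydroxy-3-methylideneoxolan-2-one (racemic) | C=C1C(O)COC1=O | intermediate
6 | 4-acetoxy-3-methylideneoxolan-2-one (racemic) | C=C1C(OC(C)=O)COC1=O | intermediate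
7 | diethyl 4-oxocyclohexane-1,1-dicarboxylate | CCOC(=O)C1(CCC(=O)CC1)C(=O)OCC | starting material
8 | lithium enolate of 7 (not isolated) | CCOC(=O)C1(CCC([O-])=CC1)C(=O)OCC.[Li+] | intermediate
9 | diethyl 3-methyl-4-oxocyclohexane-1,1-dicarboxylate (racemic) | CCOC(=O)C1(CCC(=O)C(C)C1)C(=O)OCC | intermediate
10 | diethyl 3-chloro-3-methyl-4-oxocyclohexane-1,1-dicarboxylate (racemic, not isolated) | CCOC(=O)C1(CCC(=O)C(C)(Cl)C1)C(=O)OCC | intermediate
11 | diethyl 3-methyl-4-oxocyclohex-2-ene-1,1-dicarboxylate | CCOC(=O)C1(CCC(=O)C(C)=C1)C(=O)OCC | intermediate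
12 | 2-(3-chloropropyl)-1,3-dioxolane | ClCCCC1OCCO1 | starting material
13 | [3-(1,3-dioxolan-2-yl)propyl]magnesium chloride (not isolated) | Cl[Mg]CCCC1OCCO1 | intermediate
14 | chloromagnesium enolate after conjugate addition, C5 set (not isolated) | CC1=C(O[Mg]Cl)CCC(C(=O)OCC)(C(=O)OCC)[C@H]1CCCC1OCCO1 | intermediate
15 | diethyl (2S,3R)-2-[3-(1,3-dioxolan-2-yl)propyl]-3-(hydroxymethyl)-3-methyl-4-oxocyclohexane-1,1-dicarboxylate | C[C@@]1(CO)C(=O)CCC(C(=O)OCC)(C(=O)OCC)[C@H]1CCCC1OCCO1 | intermediate
16 | tosylhydrazone of 15 (not isolated) | C[C@@]1(CO)C(=NNS(=O)(=O)c2ccc(C)cc2)CCC(C(=O)OCC)(C(=O)OCC)[C@H]1CCCC1OCCO1 | intermediate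
17 | diethyl (2S,3R)-2-[3-(1,3-dioxolan-2-yl)propyl]-3-(hydroxymethyl)-3-methylcyclohexane-1,1-dicarboxylate | C[C@@]1(CO)CCCC(C(=O)OCC)(C(=O)OCC)[C@H]1CCCC1OCCO1 | intermediate
18 | [(2S,3R)-2-[3-(1,3-dioxolan-2-yl)propyl]-3-methylcyclohexane-1,1,3-triyl]trimethanol | C[C@@]1(CO)CCCC(CO)(CO)[C@H]1CCCC1OCCO1 | intermediate
19 | {(7S,8R)-7-[3-(1,3-dioxolan-2-yl)propyl]-3,3,8-trimethyl-2,4-dioxaspiro[5.5]undecan-8-yl}methanol | C[C@@]1(CO)CCCC2(COC(C)(C)OC2)[C@H]1CCCC1OCCO1 | intermediate
20 | (7R,8R)-7-[3-(1,3-dioxolan-2-yl)propyl]-3,3,8-trimethyl-2,4-dioxaspiro[5.5]undecane-8-carbaldehyde | C[C@@]1(C=O)CCCC2(COC(C)(C)OC2)[C@H]1CCCC1OCCO1 | intermediate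
21 | (7S,8S)-7-[3-(1,3-dioxolan-2-yl)propyl]-8-ethenyl-3,3,8-trimethyl-2,4-dioxaspiro[5.5]undecane | C[C@@]1(C=C)CCCC2(COC(C)(C)OC2)[C@H]1CCCC1OCCO1 | intermediate
22 | 4-[(1S,2S)-2-ethenyl-6,6-bis(hydroxymethyl)-2-methylcyclohexyl]butanal | C[C@@]1(C=C)CCCC(CO)(CO)[C@H]1CCCC=O | intermediate
23 | (E)-enamine of 22 and 5-benzyl-2,2,3-trimethylimidazolidin-4-one, catalyst centre racemic (not isolated) | C[C@@]1(C=C)CCCC(CO)(CO)[C@H]1CC/C=C/N1C(Cc2ccccc2)C(=O)N(C)C1(C)C | intermediate
24 | ring-B-closed iminium ion carrying the primary C11 radical (not isolated) | C[C@@]12CCCC(CO)(CO)[C@H]1CC[C@H](C=[N+]3C(Cc4ccccc4)C(=O)N(C)C3(C)C)[C@H]2[CH2] | intermediate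
25 | (1R,2S,4aS,8aS)-5,5-bis(hydroxymethyl)-8a-methyl-1-[2-(2-oxo-2,5-dihydrofuran-3-yl)ethyl]decahydronaphthalene-2-carbaldehyde; labdane numbering 5S,8S,9R,10S | C[C@@]12CCCC(CO)(CO)[C@H]1CC[C@H](C=O)[C@H]2CCC1=CCOC1=O | target

**Step count:** 13 steps in total. The longest linear sequence is 10 steps (steps 4–13, from 7).

**Steps most likely to fail**

1. Step 13 (Proposed new method).
   - What may go wrong: alkylation of the amine catalyst by the electrophilic lactone, 7-endo instead of 6-exo closure, hydrogen abstraction by the C11 radical before it meets the lactone, or poor facial selectivity at C9.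
   - Fallback: the same bonds are made as single events of known radical chemistry, from 22 back to 25.
   - Organocatalytic α-selenenylation of 22 with N-(phenylselanyl)phthalimide should give the α-(phenylselanyl) aldehyde F1.
   - Irradiation in benzene should trigger phenylselanyl group-transfer 6-exo cyclisation to the decalin selenide F2.
   - (Me3Si)3SiH/AIBN should release the C11 radical from F2 for a Giese addition to 6, giving the saturated β-acetoxy lactone F3.
   - Triethylamine should then eliminate acetic acid (E1cB) to 25.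

2. Step 6.
   - What may go wrong: sluggish conjugate addition next to the quaternary malonate carbon, insufficient enantio-induction on this hindered enone, or retro-aldol loss of formaldehyde from the magnesium aldolate.
   - Fallback: resolution replaces asymmetric catalysis, from 11 back to 18.
   - The stoichiometric cuprate from 13 (CuBr·SMe2, TMSCl, THF, −78 °C) should give the racemic trimethylsilyl enol ether F4.
   - Mukaiyama aldol hydroxymethylation (aq. CH2O, Yb(OTf)3) should give the racemic keto alcohol F5.
   - Esterification with N-Boc-L-phenylalanine (DCC, DMAP) should give the wanted diastereomeric ester F6 and the unwanted diastereomeric ester F7, to be separated by chromatography or crystallisation.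
   - F6 is taken through the conditions of step 7 via the ester tosylhydrazone F8 to the deoxygenated ester F9.
   - The LiAlH4 reduction of step 8 cleaves the auxiliary ester together with the malonate and arrives at 18.

3. Step 7.
   - What may go wrong: slow condensation at the neopentyl ketone, retro-aldol cleavage on heating, or elimination to an alkene instead of reduction.
   - Fallback: radical instead of ionic deoxygenation, from 15 back to 17.
   - NaBH4 should give the 1,3-diol F10.
   - Thiocarbonyldiimidazole should give the six-membered cyclic thionocarbonate F11.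
   - Bu3SnH/AIBN (Barton–McCombie type) should cleave the C–O bond that leads to the secondary C1 radical, and hydrolytic work-up should free the C9 carbinol, giving 17.
   - No vinyl group is present at this stage, so no radical vinyl shift can interfere.

**Further compounds**
F1 | step 13 | 4-[(1S,2S)-2-ethenyl-6,6-bis(hydroxymethyl)-2-methylcyclohexyl]-2-(phenylselanyl)butanal (epimers at the selenium-bearing carbon) | C[C@@]1(C=C)CCCC(CO)(CO)[C@H]1CCC([Se]c1ccccc1)C=O
F2 | step 13 | (1R,2S,4aS,8aR)-5,5-bis(hydroxymethyl)-8a-methyl-1-[(phenylselanyl)methyl]decahydronaphthalene-2-carbaldehyde | C[C@@]12CCCC(CO)(CO)[C@H]1CC[C@H](C=O)[C@H]2C[Se]c1ccccc1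
F3 | step 13 | saturated 4-acetoxy lactone adduct (isomers at the two lactone centres) | C[C@@]12CCCC(CO)(CO)[C@H]1CC[C@H](C=O)[C@H]2CCC1C(OC(C)=O)COC1=O
F4 | step 6 | racemic trimethylsilyl enol ether (both enantiomers) | CC1=C(O[Si](C)(C)C)CCC(C(=O)OCC)(C(=O)OCC)[C@H]1CCCC1OCCO1.CC1=C(O[Si](C)(C)C)CCC(C(=O)OCC)(C(=O)OCC)[C@@H]1CCCC1OCCO1
F5 | step 6 | racemic keto alcohol, relative configuration of 15 (both enantiomers) | C[C@@]1(CO)C(=O)CCC(C(=O)OCC)(C(=O)OCC)[C@H]1CCCC1OCCO1.C[C@]1(CO)C(=O)CCC(C(=O)OCC)(C(=O)OCC)[C@@H]1CCCC1OCCO1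
F6 | step 6 | N-Boc-L-phenylalanine ester of 15 (wanted diastereomer) | C[C@@]1(COC(=O)[C@H](Cc2ccccc2)NC(=O)OC(C)(C)C)C(=O)CCC(C(=O)OCC)(C(=O)OCC)[C@H]1CCCC1OCCO1
F7 | step 6 | N-Boc-L-phenylalanine ester of the enantiomer of 15 (unwanted diastereomer) | C[C@]1(COC(=O)[C@H](Cc2ccccc2)NC(=O)OC(C)(C)C)C(=O)CCC(C(=O)OCC)(C(=O)OCC)[C@@H]1CCCC1OCCO1
F8 | step 6 | tosylhydrazone of F6 | C[C@@]1(COC(=O)[C@H](Cc2ccccc2)NC(=O)OC(C)(C)C)C(=NNS(=O)(=O)c2ccc(C)cc2)CCC(C(=O)OCC)(C(=O)OCC)[C@H]1CCCC1OCCO1
F9 | step 6 | N-Boc-L-phenylalanine ester of 17 | C[C@@]1(COC(=O)[C@H](Cc2ccccc2)NC(=O)OC(C)(C)C)CCCC(C(=O)OCC)(C(=O)OCC)[C@H]1CCCC1OCCO1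
F10 | step 7 | 1,3-diol from ketone reduction of 15 (carbinol epimers) | C[C@@]1(CO)C(O)CCC(C(=O)OCC)(C(=O)OCC)[C@H]1CCCC1OCCO1
F11 | step 7 | six-membered cyclic thionocarbonate of F10 | C[C@@]12COC(=S)OC1CCC(C(=O)OCC)(C(=O)OCC)[C@H]2CCCC1OCCO1
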